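The final ring closed is the 1,4-dioxin, formed by joining the bay-region hydroxyl oxygen of ring C (dibenzofuran C1–OH) to the C–H carbon of ring A that is para to the ring A phenol and adjacent to the ether carbon linking rings A and C. Two-electron oxidation of that phenol with PhI(OAc)2 turns this carbon into an electrophile, so one operation forges the last C–O bond and delivers the complete ring system as its hexamethyl ether. The precursor is a hexamethylated diaryl ether bisphenol, made by Ullmann coupling of a formylated dibenzofuranol with a bromo-aldehyde carrying rings A and E; Baeyer–Villiger oxidation then unmasks both phenols together.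

Key step: step 9

Remark: ring A is the pentaoxygenated benzene ring, rings C and D are the dibenzofuran (standard dibenzofuran locants), ring E is the pendant 3,5-dioxygenated phenoxy ring; 2,6-dibromo-4-methoxyphenol and 5-bromo-4-fluoro-2-methoxybenzaldehyde are taken as catalogue compounds (each is otherwise one bromination away from 4-methoxyphenol or 4-fluoro-2-methoxybenzaldehyde).

Step 1
Reactants: 1 2,6-dibromo-4-methoxyphenol; 2 (3,5-dimethoxyphenyl)boronic acid
Product: 3 1,3-dibromo-2-(3,5-dimethoxyphenoxy)-5-methoxybenzene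
Conditions: Cu(OAc)2 (1.0 equiv, kept divalent by O2), pyridine (5 equiv), 4 Å MS, CH2Cl2, O2 (1 atm), rt
Reagents that add atoms: none
Why: Chan–Lam oxidative O-arylation is well suited to 2,6-dihalogenated phenols and simple arylboronic acids and, unlike an Ullmann reaction of this phenol, should leave both C–Br bonds untouched.

Step 2
Reactants: 3 1,3-dibromo-2-(3,5-dimethoxyphenoxy)-5-methoxybenzene
Product: 5 3-bromo-2-(3,5-dimethoxyphenoxy)-5-methoxybenzaldehyde, via aryllithium 4 (not isolated)
Conditions: n-BuLi (1.05 equiv), THF, −78 °C; then DMF, −78 °C → rt; 1 M HCl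
Reagents that add atoms: N,N-dimethylformamide CN(C)C=O
Why: Bromine–lithium exchange on the symmetrical dibromide should stop after one exchange at −78 °C (the ortho aryloxy group stabilises the aryllithium, which resists a second exchange), and Bouveault formylation with DMF then gives the aldehyde.

Step 3
Reactants: 6 5-bromo-4-fluoro-2-methoxybenzaldehyde; 7 3,5-dimethoxyphenol
Product: 8 5-bromo-4-(3,5-dimethoxyphenoxy)-2-methoxybenzaldehyde
Conditions: K2CO3 (1.5 equiv), DMF, 80 °C
Reagents that add atoms: none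
Why: Nucleophilic aromatic substitution (SNAr): the fluoride para to the formyl group is displaced by the phenoxide oxygen, while the bromide, meta to the formyl group, is inert.

Step 4
Reactants: 8 5-bromo-4-(3,5-dimethoxyphenoxy)-2-methoxybenzaldehyde
Product: 9 3,7,9-trimethoxydibenzo[b,d]furan-2-carbaldehyde
Conditions: Pd(OAc)2 (5 mol%), PCy3·HBF4 (10 mol%), K2CO3 (2 equiv), DMA, 130 °C, argon
Reagents that add atoms: none
Why: Palladium-catalysed intramolecular direct arylation (concerted metalation–deprotonation) of an ortho-bromo diaryl ether; the two ring D carbons ortho to the ether oxygen are equivalent, so only one dibenzofuran can form.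

Step 5
Reactants: 9 3,7,9-trimethoxydibenzo[b,d]furan-2-carbaldehyde
Product: 11 3,7,9-trimethoxydibenzo[b,d]furan-2-ol, via aryl formate 10 (not isolated)
Conditions: mCPBA (1.3 equiv), CH2Cl2, 0 °C → rt; then K2CO3, MeOH, rt
Reagents that add atoms: 3-chloroperoxybenzoic acid O=C(OO)c1cccc(Cl)c1
Why: Baeyer–Villiger (Dakin-type) oxidation: the aryl group, made electron-rich by the para furan oxygen and the ortho methoxy group, should migrate in preference to hydride, and methanolysis of the formate frees the phenol.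

Step 6
Reactants: 11 3,7,9-trimethoxydibenzo[b,d]furan-2-ol
Product: 12 2-hydroxy-3,7,9-trimethoxydibenzo[b,d]furan-1-carbaldehyde
Conditions: MgCl2 (2 equiv), Et3N (4 equiv), (CH2O)n (8 equiv), MeCN, reflux; then 1 M HCl
Reagents that add atoms: formaldehyde (as paraformaldehyde) C=O
Why: Casnati–Skattebøl ortho-formylation: magnesium bound to the phenoxide delivers formaldehyde only ortho to the hydroxyl, and since C3 carries OMe the bay carbon C1 is the only site.

Step 7
Reactants: 12 2-hydroxy-3,7,9-trimethoxydibenzo[b,d]furan-1-carbaldehyde; 5 3-bromo-2-(3,5-dimethoxyphenoxy)-5-methoxybenzaldehyde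
Product: 13 2-[2-(3,5-dimethoxyphenoxy)-3-formyl-5-methoxyphenoxy]-3,7,9-trimethoxydibenzo[b,d]furan-1-carbaldehyde
Conditions: CuI (20 mol%), picolinic acid (40 mol%), K3PO4 (2.0 equiv), DMSO, 100 °C, argon
Reagents that add atoms: none
Why: Ullmann diaryl ether synthesis with a CuI/picolinic acid system suited to ortho-substituted partners; each component has a single reactive site (one phenol, one bromide) and both formyl groups should be inert to K3PO4 in DMSO.

Step 8
Reactants: 13 2-[2-(3,5-dimethoxyphenoxy)-3-formyl-5-methoxyphenoxy]-3,7,9-trimethoxydibenzo[b,d]furan-1-carbaldehyde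
Product: 15 2-[2-(3,5-dimethoxyphenoxy)-3-hydroxy-5-methoxyphenoxy]-3,7,9-trimethoxydibenzo[b,d]furan-1-ol, via bis-formate 14 (not isolated)
Conditions: mCPBA (2.6 equiv), CH2Cl2, 0 °C → rt; then K2CO3, degassed MeOH, 0 °C, argon
Reagents that add atoms: 3-chloroperoxybenzoic acid O=C(OO)c1cccc(Cl)c1
Why: Twofold Baeyer–Villiger oxidation: each formyl group sits ortho to an aryloxy substituent on an electron-rich ring, so aryl migration should give the bis-formate, which shields both phenols from the peracid until mild methanolysis releases them together.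

Step 9
Reactants: 15 2-[2-(3,5-dimethoxyphenoxy)-3-hydroxy-5-methoxyphenoxy]-3,7,9-trimethoxydibenzo[b,d]furan-1-ol
Product: 18 ring-A-monophenol hexamethyl ether of the target (dioxin closed), via aryloxy-λ3-iodane 16 (not isolated), via cyclohexadienone 17 (not isolated)
Conditions: PhI(OAc)2 (1.05 equiv, added over 1 h), (CF3)2CHOH (5 mM in 15), −20 → 0 °C, argon
Reagents that add atoms: none
Why: Proposed new method: exchange of one acetate on iodine for the ring A phenol oxygen (the less hindered phenol, with one free ortho position) gives aryloxy-λ3-iodane 16, in which departure of PhI makes the ring A carbons ortho and para to that oxygen electrophilic (phenoxonium character); the ring C hydroxyl (dibenzofuran O1), held alongside by the existing diaryl ether, adds to the para C–H carbon to give cyclohexadienone 17, which tautomerises to phenol 18, the closest known reaction types being trivalent-iodine phenol dearomatisations with intramolecular oxygen nucleophiles in fluoroalcohol solvents and oxidative cyclisations of hydroxylated diaryl ethers to dibenzodioxins. The one ring closed is the 1,4-dioxin, by a six-membered C–O closure onto the terminus of the ring A π-system; the sp3 carbon of 17 is racemic and is erased on re-aromatisation, so no stereocentre has to be controlled. Three selectivities are needed. First, oxidation must start at ring A: the ring C hydroxyl lies in the bay region between the aryloxy group and ring D, should exchange slowly and reversibly on iodine, and has no nucleophile within reach once oxidised, whereas only the ring A iodane can collapse intramolecularly. Second, the tether also reaches the neighbouring ring A carbon that carries the ring E ether (ipso attack, also six-membered); that carbon is fully substituted and shielded, ketal formation there should be reversible in acidic HFIP, and only para attack is made irreversible by tautomerisation. Third, over-oxidation of the more electron-rich product is held back by one equivalent of oxidant, slow addition, high dilution, low temperature and a non-nucleophilic solvent.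

Step 10
Reactants: 18 ring-A-monophenol hexamethyl ether of the target
Product: 19 CNP0256302.0 (the target heptaphenol)
Conditions: BBr3 (15 equiv), CH2Cl2, −78 °C → rt; then MeOH, 0 °C; H2O
Reagents that add atoms: none
Why: Lewis-acid-mediated demethylation: BBr3 complexes each methoxy oxygen and bromide cleaves the O–CH3 bond by SN2, whereas the diaryl ether, dioxin and furan C–O bonds (sp2 carbon on both sides) cannot be cleaved this way.

Compound list
1 | 2,6-dibromo-4-methoxyphenol | COc1cc(Br)c(O)c(Br)c1 | starting material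
2 | (3,5-dimethoxyphenyl)boronic acid | COc1cc(OC)cc(B(O)O)c1 | starting material
3 | 1,3-dibromo-2-(3,5-dimethoxyphenoxy)-5-methoxybenzene | COc1cc(Br)c(Oc2cc(OC)cc(OC)c2)c(Br)c1 | intermediate
4 | [3-bromo-2-(3,5-dimethoxyphenoxy)-5-methoxyphenyl]lithium (not isolated) | [Li]c1cc(OC)cc(Br)c1Oc1cc(OC)cc(OC)c1 | intermediate
5 | 3-bromo-2-(3,5-dimethoxyphenoxy)-5-methoxybenzaldehyde | COc1cc(Br)c(Oc2cc(OC)cc(OC)c2)c(C=O)c1 | intermediate
6 | 5-bromo-4-fluoro-2-methoxybenzaldehyde | COc1cc(F)c(Br)cc1C=O | starting material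
7 | 3,5-dimethoxyphenol | COc1cc(O)cc(OC)c1 | starting material
8 | 5-bromo-4-(3,5-dimethoxyphenoxy)-2-methoxybenzaldehyde | COc1cc(Oc2cc(OC)cc(OC)c2)c(Br)cc1C=O | intermediate
9 | 3,7,9-trimethoxydibenzo[b,d]furan-2-carbaldehyde | COc1cc2oc3cc(OC)cc(OC)c3c2cc1C=O | intermediate
10 | 3,7,9-trimethoxydibenzo[b,d]furan-2-yl formate (not isolated) | COc1cc2oc3cc(OC)cc(OC)c3c2cc1OC=O | intermediate
11 | 3,7,9-trimethoxydibenzo[b,d]furan-2-ol | COc1cc2oc3cc(OC)cc(OC)c3c2cc1O | intermediate
12 | 2-hydroxy-3,7,9-trimethoxydibenzo[b,d]furan-1-carbaldehyde | COc1cc2oc3cc(OC)cc(OC)c3c2c(C=O)c1O | intermediate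
13 | 2-[2-(3,5-dimethoxyphenoxy)-3-formyl-5-methoxyphenoxy]-3,7,9-trimethoxydibenzo[b,d]furan-1-carbaldehyde | COc1cc(C=O)c(Oc2cc(OC)cc(OC)c2)c(Oc2c(OC)cc3oc4cc(OC)cc(OC)c4c3c2C=O)c1 | intermediate
14 | 2-[2-(3,5-dimethoxyphenoxy)-3-(formyloxy)-5-methoxyphenoxy]-3,7,9-trimethoxydibenzo[b,d]furan-1-yl formate (not isolated) | COc1cc(OC=O)c(Oc2cc(OC)cc(OC)c2)c(Oc2c(OC)cc3oc4cc(OC)cc(OC)c4c3c2OC=O)c1 | intermediate
15 | 2-[2-(3,5-dimethoxyphenoxy)-3-hydroxy-5-methoxyphenoxy]-3,7,9-trimethoxydibenzo[b,d]furan-1-ol (hexamethyl diaryl ether bisphenol, ring A C–H still open) | COc1cc(OC)cc(Oc2c(O)cc(OC)cc2Oc2c(OC)cc3oc4cc(OC)cc(OC)c4c3c2O)c1 | intermediate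
16 | acetoxy(phenyl)-λ3-iodanyl derivative of 15 at the ring A phenol oxygen (not isolated) | CC(=O)OI(Oc1cc(OC)cc(Oc2c(OC)cc3oc4cc(OC)cc(OC)c4c3c2O)c1Oc1cc(OC)cc(OC)c1)c1ccccc1 | intermediate
17 | ring A cyclohexa-2,5-dienone formed by attack of dibenzofuran O1 at the ring A carbon para to the carbonyl; racemic at that sp3 carbon (not isolated) | O=C1C=C(OC)C2Oc3c(c(OC)cc4oc5cc(OC)cc(OC)c5c34)OC2=C1Oc1cc(OC)cc(OC)c1 | intermediate
18 | hexamethyl ether of the target: dibenzo-1,4-dioxin in which O1 and O2 of a 3,7,9-trimethoxydibenzofuran-1,2-diyl unit bridge two adjacent ring A carbons; round ring A from the carbon on O2: C–O(3,5-dimethoxyphenyl), C–OH, C–H, C–OMe, carbon on O1 | COc1cc(OC)cc(Oc2c(O)cc(OC)c3c2Oc2c(OC)cc4oc5cc(OC)cc(OC)c5c4c2O3)c1 | intermediate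
19 | CNP0256302.0: as 18 with all six OMe groups replaced by OH (no stereocentres) | Oc1cc(O)cc(Oc2c(O)cc(O)c3c2Oc2c(O)cc4oc5cc(O)cc(O)c5c4c2O3)c1 | target

Total step count: 10. Longest linear sequence: 8 steps (6 and 7 to 19, steps 3–10); the ring A/E branch (steps 1–2) joins at step 7.

Steps most likely to fail

Step 9 (proposed new method). What may go wrong: oxidation starting at the ring C phenol or at the electron-rich outer rings; ipso capture at the ring A carbon carrying the ring E ether, followed by loss of 3,5-dimethoxyphenol; or further oxidation of the product to a quinone. Fallback (sets out from 12, returns at 18): the dioxin is built by the classical pair of SNAr followed by intramolecular Ullmann etherification, with the two catechol oxygens told apart by the formyl group of 12. 12 is O-benzylated (BnBr, K2CO3, DMF) to 2-(benzyloxy)-3,7,9-trimethoxydibenzofuran-1-carbaldehyde F1. Baeyer–Villiger oxidation (mCPBA) gives 2-(benzyloxy)-3,7,9-trimethoxydibenzofuran-1-yl formate F2, which is methanolysed (K2CO3, MeOH) to the bay-region phenol 2-(benzyloxy)-3,7,9-trimethoxydibenzofuran-1-ol F3. In parallel, 3-fluoro-4-methoxyphenol F4 is ortho-formylated (MgCl2, Et3N, (CH2O)n) to 4-fluoro-2-hydroxy-5-methoxybenzaldehyde F5. This is brominated at the remaining position ortho to the hydroxyl (NBS, MeCN) to 3-bromo-4-fluoro-2-hydroxy-5-methoxybenzaldehyde F6 and O-arylated with 2 (Cu(OAc)2, pyridine, O2) to 3-bromo-2-(3,5-dimethoxyphenoxy)-4-fluoro-5-methoxybenzaldehyde F7. The phenoxide of F3 displaces the fluoride of F7, which is para to the formyl group (Cs2CO3, DMSO, 90 °C), to give the benzyl-protected bromo diaryl ether F8. BCl3 with pentamethylbenzene (CH2Cl2, −78 °C) removes the benzyl group to give the bromo phenol F9. CuI/picolinic acid/K3PO4 (DMSO, 90 °C) closes the dioxin onto the neighbouring C–Br bond to give the dioxin aldehyde F10. mCPBA then gives the formate F11, and K2CO3/MeOH gives 18.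

Step 7. What may go wrong: slow C–O bond formation between the chelated, formyl-deactivated and doubly ortho-substituted phenoxide of 12 and the ortho-substituted bromide 5, so that protodebromination of 5 takes over. Fallback (sets out from 12, returns at 13): the formyl group of 12 is masked (ethylene glycol, TsOH cat., benzene, Dean–Stark) as 1-(1,3-dioxolan-2-yl)-3,7,9-trimethoxydibenzofuran-2-ol F12, now an electron-rich, non-chelated phenol. F12 is joined to 5 by palladium-catalysed C–O coupling (Pd(OAc)2, t-BuXPhos, K3PO4, toluene, 100 °C) to give the acetal-protected diaryl ether F13, and 1 M HCl in THF returns 13.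

Step 8. What may go wrong: hydride instead of aryl migration at the less electron-rich ring A formyl group (giving the benzoic acid), or peracid attack on the electron-rich outer rings during the twofold oxidation. Fallback (sets out from 3 and 12, returns at 15): the ring A oxygen is introduced by C–Br hydroxylation, so only the ring C formyl group needs a Baeyer–Villiger step. 12 is coupled under the step 7 conditions with an excess of dibromide 3 to give the mono-ether 2-[3-bromo-2-(3,5-dimethoxyphenoxy)-5-methoxyphenoxy]-3,7,9-trimethoxydibenzofuran-1-carbaldehyde F14. mCPBA gives its formate F15, and K2CO3/MeOH gives the bromo phenol F16. Palladium-catalysed hydroxylation of the remaining C–Br bond (Pd2(dba)3, t-BuXPhos, KOH, dioxane/H2O, 100 °C) gives 15.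

Further compounds
F1 | step 9 | 2-(benzyloxy)-3,7,9-trimethoxydibenzo[b,d]furan-1-carbaldehyde | COc1cc2oc3cc(OC)cc(OC)c3c2c(C=O)c1OCc1ccccc1
F2 | step 9 | 2-(benzyloxy)-3,7,9-trimethoxydibenzo[b,d]furan-1-yl formate | COc1cc2oc3cc(OC)cc(OC)c3c2c(OC=O)c1OCc1ccccc1
F3 | step 9 | 2-(benzyloxy)-3,7,9-trimethoxydibenzo[b,d]furan-1-ol | COc1cc2oc3cc(OC)cc(OC)c3c2c(O)c1OCc1ccccc1
F4 | step 9 | 3-fluoro-4-methoxyphenol | COc1ccc(O)cc1F
F5 | step 9 | 4-fluoro-2-hydroxy-5-methoxybenzaldehyde | COc1cc(C=O)c(O)cc1F
F6 | step 9 | 3-bromo-4-fluoro-2-hydroxy-5-methoxybenzaldehyde | COc1cc(C=O)c(O)c(Br)c1F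
F7 | step 9 | 3-bromo-2-(3,5-dimethoxyphenoxy)-4-fluoro-5-methoxybenzaldehyde | COc1cc(C=O)c(Oc2cc(OC)cc(OC)c2)c(Br)c1F
F8 | step 9 | 4-{[2-(benzyloxy)-3,7,9-trimethoxydibenzo[b,d]furan-1-yl]oxy}-3-bromo-2-(3,5-dimethoxyphenoxy)-5-methoxybenzaldehyde | COc1cc(C=O)c(Oc2cc(OC)cc(OC)c2)c(Br)c1Oc1c(OCc2ccccc2)c(OC)cc2oc3cc(OC)cc(OC)c3c12
F9 | step 9 | 3-bromo-2-(3,5-dimethoxyphenoxy)-4-[(2-hydroxy-3,7,9-trimethoxydibenzo[b,d]furan-1-yl)oxy]-5-methoxybenzaldehyde | COc1cc(C=O)c(Oc2cc(OC)cc(OC)c2)c(Br)c1Oc1c(O)c(OC)cc2oc3cc(OC)cc(OC)c3c12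
F10 | step 9 | dioxin aldehyde: 18 with CHO in place of the ring A hydroxyl | COc1cc(OC)cc(Oc2c(C=O)cc(OC)c3c2Oc2c(OC)cc4oc5cc(OC)cc(OC)c5c4c2O3)c1
F11 | step 9 | formate ester of 18 at the ring A hydroxyl | COc1cc(OC)cc(Oc2c(OC=O)cc(OC)c3c2Oc2c(OC)cc4oc5cc(OC)cc(OC)c5c4c2O3)c1
F12 | step 7 | 1-(1,3-dioxolan-2-yl)-3,7,9-trimethoxydibenzo[b,d]furan-2-ol | COc1cc2oc3cc(OC)cc(OC)c3c2c(C2OCCO2)c1O
F13 | step 7 | 2-(3,5-dimethoxyphenoxy)-3-{[1-(1,3-dioxolan-2-yl)-3,7,9-trimethoxydibenzo[b,d]furan-2-yl]oxy}-5-methoxybenzaldehyde | COc1cc(C=O)c(Oc2cc(OC)cc(OC)c2)c(Oc2c(OC)cc3oc4cc(OC)cc(OC)c4c3c2C2OCCO2)c1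
F14 | step 8 | 2-[3-bromo-2-(3,5-dimethoxyphenoxy)-5-methoxyphenoxy]-3,7,9-trimethoxydibenzo[b,d]furan-1-carbaldehyde | COc1cc(Br)c(Oc2cc(OC)cc(OC)c2)c(Oc2c(OC)cc3oc4cc(OC)cc(OC)c4c3c2C=O)c1
F15 | step 8 | 2-[3-bromo-2-(3,5-dimethoxyphenoxy)-5-methoxyphenoxy]-3,7,9-trimethoxydibenzo[b,d]furan-1-yl formate | COc1cc(Br)c(Oc2cc(OC)cc(OC)c2)c(Oc2c(OC)cc3oc4cc(OC)cc(OC)c4c3c2OC=O)c1
F16 | step 8 | 2-[3-bromo-2-(3,5-dimethoxyphenoxy)-5-methoxyphenoxy]-3,7,9-trimethoxydibenzo[b,d]furan-1-ol | COc1cc(Br)c(Oc2cc(OC)cc(OC)c2)c(Oc2c(OC)cc3oc4cc(OC)cc(OC)c4c3c2O)c1
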